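Early readings already fade. Between the first two intervals of Monday's run, with target still under 10.7%, the rate of making target falls. Read as a pseudo-first-order decay, this gives the fade rate, the fractional loss of rate per hour at low conversion: 0.120 h⁻¹. It is a reading and carries the scatter of the points.

in all of them: catalyst 0.13 mol%; added ligand 44 µM

| charge | starting material | partner | remark |
|---|---|---|---|
| Monday's | 0.025 M | 1.5 equiv | run made earlier |
| Friday's | 0.10 M | 1.5 equiv | run made earlier |
| flask | 0.050 M | 1.50 equiv |  |

- Monday's (time / h: target / %): 3.00: 6.3; 6.00: 10.7; 12.0: 15.7; 25.0: 21.5; 40.0: 26.1
- Friday's (time / h: target / %): 4.00: 29.0; 10.0: 46.0; 20.0: 58.1; 30.0: 64.3; 40.0: 66.7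

(each reading ± 0.3 percentage points)

1. apparent order in partner when 10% of the starting material are converted (percent change of the rate of making target for one percent more partner charged)



The flask is charged with the same [added ligand] as both earlier runs, so this reckoning freezes the fade rate at Monday's value. Monday's run passes 10% at 5.52 h, and Friday's run before 1.38 h. The flask's [starting material] is the geometric mean of theirs, so its wait is put near 2.76 h. One percent more partner shortens that wait by about one percent, and the rate then arrives less faded. The apparent order is therefore about one plus fade rate times wait: 1.33.

The forecast differs from this reckoning: 0.7, between 0.15 and 1.1, “a partner order somewhat below one”.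

    starting material + partner + catalyst → target + catalyst, rate k1*[starting material]*[partner]*[catalyst]/(1 + ([starting material]/sat1)) (1.57 mM, k = 128 L² mol⁻² s⁻¹)
    catalyst + added ligand ⇌ idle complex (K = 1.04 × 10⁵ L mol⁻¹, k = 1.49 L mol⁻¹ s⁻¹)
    2 partner → homo dimer (k = 1.96 × 10⁻⁴ L mol⁻¹ s⁻¹)

The flask gives 1.4, reaching 10% at 0.0830 d. The fit of the true steps without the loss to idle complex gives 1.08. The fade rate with that wait gives 1.24. Twice the catalyst shortens the wait by about that factor, so for that flask the fade rate gives a factor on the rate of 2.25, and the simulated factor is 2.66.

The earlier runs and the new flask were generated by integration on assumed constants; noise was put on by code.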